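The earlier runs and the new flask were generated by integration from invented constants; noise was put on by code.

Cedar's reagent charge stood to maple's as 2.05 to one, yet its left-handed product at 8.00 min stood to maple's as 1.58 to one, although each turn of the listed step takes one reagent.

| flask | left-handed substrate | right-handed substrate | reagent | free catalyst | remark | time |
|---|---|---|---|---|---|---|
| maple | 0.18 M | 0.18 M | 0.39 M | 36 mM | run made earlier |  |
| oak | 0.18 M | 0.18 M | 0.60 M | 36 mM | run made earlier |  |
| cedar | 0.18 M | 0.18 M | 0.80 M | 36 mM | run made earlier |  |
| Wednesday's | 0.18 M | 0.18 M | 0.450 M | 36 mM |  | 8.0 min |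
| Monday's | 0.18 M | 0.18 M | 0.680 M | 36 mM |  | 8.0 min |

- maple (time / min: left-handed product / %, left-handed substrate / %): 0.667: 3.0, 47.6; 1.33: 5.0, 44.4; 2.50: 8.8, 42.4; 4.00: 12.0, 41.7; 8.00: 12.9, 38.4
- oak (time / min: left-handed product / %, left-handed substrate / %): 0.667: 4.9, 43.8; 1.33: 7.6, 43.6; 2.50: 11.5, 41.3; 4.00: 14.6, 35.9; 8.00: 18.2, 33.7
- cedar (time / min: left-handed product / %, left-handed substrate / %): 0.667: 5.2, 44.9; 1.33: 9.2, 42.1; 2.50: 13.8, 38.5; 4.00: 16.2, 35.0; 8.00: 20.4, 30.2

(each reading ± 1 percentage point)

- free catalyst is single-handed; left-handed substrate and right-handed substrate are mirror images of each other, charged as a racemate, each of them at the stated concentration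
- steps thought possible: reagent + free catalyst + left-handed substrate -> free catalyst + left-handed product; reagent + free catalyst + right-handed substrate -> free catalyst + right-handed product; left-handed substrate <-> right-handed substrate; free catalyst -> spent catalyst A; 2 reagent -> self-condensation product; 2 free catalyst -> spent catalyst B

- which of the two there is more of at the end, Wednesday's (left-handed product / right-handed product)
- which of the two there is more of at the end, Monday's (left-handed product / right-handed product)
- left-handed product at the end, in percent of the left-handed substrate and right-handed substrate together charged, Wednesday's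
- left-handed product at the end, in percent of the left-handed substrate and right-handed substrate together charged, Monday's

My first round was plain proportion: maple's product scaled by reagent gave 22.5% for Monday's. That held the left-handed substrate at its charge, but the readings show it falling, while left-handed substrate and product together stayed near half of the charge (51.3% in maple at 8.00 min).

So I put the fall back in. Maple's readings gave a grip of 0.765 /M, the grip being the logarithm of the left-handed charge over the part of it not yet product, divided by the reagent charge, for the same catalyst charge and time. Oak gave 0.754 /M and cedar 0.655 /M. The fall clears part of the gap: cedar's grip stood to maple's as 0.856 to one, against 0.771 to one for product per reagent. Cedar's grip still read lower than maple's, so I took neighbours' means. Wednesday's, between maple and oak, came to 14.5% and Monday's, between oak and cedar, to 19.0%. Right-handed product stands in none of the readings, so my reckoning is silent on it.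

The forecast named left-handed product in both flasks and gave 15% (13.3% to 16.7%) for Wednesday's and 19.3% (17.6% to 21%) for Monday's, by “Interpolating the 8-min values”. Wednesday's gave 14.6% left-handed product against 0.259% right-handed, and Monday's 19.1% against 0.357%.

    reagent + free catalyst + left-handed substrate → free catalyst + left-handed product (k = 0.130 /M²/s)
    reagent + free catalyst + right-handed substrate → free catalyst + right-handed product (k = 0.00200 /M²/s)
    left-handed substrate ⇌ right-handed substrate (k = 5.40 × 10⁻⁴ /s)
    free catalyst → spent catalyst A (k = 3.70 × 10⁻⁴ /s)
    2 reagent → self-condensation product (k = 0.00210 /M/s)
    2 free catalyst → spent catalyst B (k = 0.0750 /M/s)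

Those results put Wednesday's grip at 0.769 /M and Monday's at 0.707 /M. The neighbour is Monday's flask charged with 2.7 M of reagent. Cedar's grip, the last one read, gives it 41.5%. The neighbour itself gave 35.6%, a grip of 0.461 /M, lower than cedar's, with 14.8% of its reagent left at 8.00 min.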